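## Retrosynthetic overview

1. The target (9) is 8-(1,1-dimethylallyl)kaempferide; the last step removes two MOM ethers from flavonol 8.
2. Ring C is formed last, by Algar–Flynn–Oyamada oxidative cyclisation of 2'-hydroxychalcone 7. Closure through the OH next to the side chain places the side chain at C8.
3. Chalcone 7 comes from Claisen–Schmidt condensation of acetophenone 5 with 4-methoxybenzaldehyde (ring B purchased).
4. The 1,1-dimethylallyl group comes from an aromatic Claisen rearrangement of the symmetric 4-O-prenyl ether of 2,4,6-trihydroxyacetophenone (ring A purchased); symmetry allows only one C-alkylation product.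
5. Order: ring A functionalised (O-prenylation, Claisen, MOM protection), then chalcone, then ring C, then deprotection.

Assumption: the target has no stereocentres (it is achiral), so "single enantiomer" does not apply; the only stereo-element in the route is the E-alkene of chalcone 7, which is consumed in step 5.

## Route

**Step 1**
Reactants: 1, 2,4,6-trihydroxyacetophenone; 2, prenyl bromide (1-bromo-3-methylbut-2-ene)
Product: 3, 1-[2,6-dihydroxy-4-(3-methylbut-2-enyloxy)phenyl]ethanone
Conditions: 2 (1.0 equiv), K2CO3 (1.1 equiv), acetone, reflux
Reagents that add atoms: prenyl bromide (2), CC(C)=CCBr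
Why: Williamson etherification; the 4-OH (para to the acetyl) is the most acidic phenol and is favoured over the 2-/6-OH groups, which flank the acetyl and are deactivated by hydrogen bonding to its carbonyl, so one equivalent of base and bromide gives mainly the 4-O-prenyl ether.

**Step 2**
Reactants: 3, 4-O-prenyl ether
Product: 4, 1-[2,4,6-trihydroxy-3-(2-methylbut-3-en-2-yl)phenyl]ethanone
Conditions: PhNEt2, 200 °C (sealed tube or microwave), Ar, 1–2 h
Reagents that add atoms: none
Why: aromatic ortho-Claisen [3,3] rearrangement transfers the prenyl group with allylic inversion to give the 1,1-dimethylallyl group; the two ortho positions (C3/C5) are equivalent by symmetry and the para position is blocked by the acetyl, so only one regioisomer can form.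

**Step 3**
Reactants: 4, C-(1,1-dimethylallyl) triol
Product: 5, 1-[2-hydroxy-4,6-bis(methoxymethoxy)-3-(2-methylbut-3-en-2-yl)phenyl]ethanone
Conditions: MOMCl (2.3 equiv), i-Pr2NEt (3 equiv), CH2Cl2, 0 °C to rt
Reagents that add atoms: chloromethyl methyl ether (MOMCl), COCCl (two equivalents incorporated)
Why: O-alkylation (acetal protection) under amine-base conditions stops when the last ortho-OH is chelated to the ketone; the 4-OH and the less hindered ortho-OH (O-6, flanked by H) react, while the 2-OH, wedged between the acetyl and the quaternary carbon, should remain free.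

**Step 4**
Reactants: 5, protected acetophenone; 6, 4-methoxybenzaldehyde
Product: 7, (E)-1-[2-hydroxy-4,6-bis(methoxymethoxy)-3-(2-methylbut-3-en-2-yl)phenyl]-3-(4-methoxyphenyl)prop-2-en-1-one
Conditions: 6 (1.2 equiv), 50% aq. KOH, EtOH, rt, 24–48 h
Reagents that add atoms: 4-methoxybenzaldehyde (6), COc1ccc(C=O)cc1
Why: Claisen–Schmidt aldol condensation of the methyl ketone with a non-enolisable aldehyde gives the thermodynamic E-enone; MOM ethers and the isolated vinyl group are inert to hydroxide.

**Step 5**
Reactants: 7, chalcone
Product: 8, 3-hydroxy-2-(4-methoxyphenyl)-5,7-bis(methoxymethoxy)-8-(2-methylbut-3-en-2-yl)-4H-chromen-4-one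
Conditions: 30% aq. H2O2, 2 M aq. NaOH, MeOH, 0 °C to rt
Reagents that add atoms: hydrogen peroxide, OO (supplies the C3–OH oxygen)
Why: Algar–Flynn–Oyamada reaction; hydroperoxide epoxidises the enone, the 2'-phenoxide opens the epoxide at Cβ (6-endo), and the dihydroflavonol is oxidised to the flavonol. Nucleophilic peroxide does not attack the unactivated vinyl group, and closure through O-2' fixes the side chain at C8.

**Step 6**
Reactants: 8, bis-MOM flavonol
Product: 9, 3,5,7-trihydroxy-2-(4-methoxyphenyl)-8-(2-methylbut-3-en-2-yl)-4H-chromen-4-one (target)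
Conditions: 3 M HCl, MeOH–THF, 45–50 °C, 1–2 h (monitor; stop at full conversion)
Reagents that add atoms: none
Why: acid-catalysed acetal hydrolysis removes both MOM groups; the aryl methyl ether is stable, and the monosubstituted alkene of the 1,1-dimethylallyl group is much harder to protonate than a prenyl alkene, so it should survive dilute acid at or below 50 °C.

## Compound list

1 | 2,4,6-trihydroxyacetophenone | CC(=O)c1c(O)cc(O)cc1O | starting material
2 | prenyl bromide (1-bromo-3-methylbut-2-ene) | CC(C)=CCBr | starting material
3 | 1-[2,6-dihydroxy-4-(3-methylbut-2-enyloxy)phenyl]ethanone | CC(=O)c1c(O)cc(OCC=C(C)C)cc1O | intermediate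
4 | 1-[2,4,6-trihydroxy-3-(2-methylbut-3-en-2-yl)phenyl]ethanone | CC(=O)c1c(O)cc(O)c(C(C)(C)C=C)c1O | intermediate
5 | 1-[2-hydroxy-4,6-bis(methoxymethoxy)-3-(2-methylbut-3-en-2-yl)phenyl]ethanone | CC(=O)c1c(OCOC)cc(OCOC)c(C(C)(C)C=C)c1O | intermediate
6 | 4-methoxybenzaldehyde | COc1ccc(C=O)cc1 | starting material
7 | (E)-1-[2-hydroxy-4,6-bis(methoxymethoxy)-3-(2-methylbut-3-en-2-yl)phenyl]-3-(4-methoxyphenyl)prop-2-en-1-one | COCOc1cc(OCOC)c(C(C)(C)C=C)c(O)c1C(=O)/C=C/c1ccc(OC)cc1 | intermediate
8 | 3-hydroxy-2-(4-methoxyphenyl)-5,7-bis(methoxymethoxy)-8-(2-methylbut-3-en-2-yl)-4H-chromen-4-one | C=CC(C)(C)c1c(OCOC)cc(OCOC)c2c(=O)c(O)c(-c3ccc(OC)cc3)oc12 | intermediate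
9 | 3,5,7-trihydroxy-2-(4-methoxyphenyl)-8-(2-methylbut-3-en-2-yl)-4H-chromen-4-one | C=CC(C)(C)c1c(O)cc(O)c2c(=O)c(O)c(-c3ccc(OC)cc3)oc12 | target

## Summary

Total steps: 6. Longest linear sequence: 6 (1 → 3 → 4 → 5 → 7 → 8 → 9; compounds 2 and 6 are purchased).

Steps most likely to fail, with fallbacks:

1. **Step 2 (thermal Claisen on the free triol).** The electron-rich product can over-react at 200 °C (cyclisation of the flanking OH onto the alkene to a trimethyldihydrobenzofuran, or abnormal Claisen). Fallback: carry the O-prenyl ether forward and rearrange late. Mono-MOM 3, make the chalcone, run the AFO reaction, remove the MOM, then rearrange the 7-O-prenyl flavonol thermally, accepting that C8 and C6 isomers may need separation.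

2. **Step 3 (regioselective bis-MOM protection).** If the MOM group goes partly onto O-2 instead of O-6, the route leads to the 6-substituted isomer. Fallback: differentiate before the rearrangement. Mono-MOM the symmetric diol 3 (no regiochemical question), run the Claisen on the 2-hydroxy-6-MOM-4-prenyloxy ketone, where chelation by the 2-OH should direct migration to C3, then MOM the new 4-OH.

3. **Step 5 (AFO reaction).** 6'-Alkoxy chalcones can divert to aurones and the yield may be low. Fallback: a two-stage ring C construction. Cyclise the chalcone to the flavone (cat. I2, DMSO), then introduce the 3-OH by C3-lithiation (LDA, −78 °C), B(OMe)3, then H2O2. This avoids electrophilic oxidants that would attack the vinyl group.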